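## Plan

- **Cuts:** both ester C–O bonds (the secondary one with inversion); each 1,5-dialdehyde arm goes back to a cis-cyclopentane-1,2-diol (glycol-cleavage retron). The two free CH2OH groups are carried as TBS ethers.
- **Ring:** the cyclopentane is cut at C(O)–C(CH3) and at C(CH2OH)–C(side chain). The adjacent CH(CH3)/CH(CH2OH) ring carbons are the β/α carbons of crotonaldehyde. The O-bearing ring carbon is a nitronate carbon. The ring CH2 and the side-chain-bearing CH are the tether and β-carbon of an enoate. This is a domino nitro-Michael/Michael (formal 3+2) event.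
- **Order:** cyclopentane (step 3), then a temporary bridged δ-lactone (2-oxabicyclo[3.2.1]octan-3-one, step 6) that ties the ring oxygen to one side-chain arm, exo-hydroxymethylation, reduction to the diol, and union with the acid arm.
- **Stereochemistry:** the (S)-diarylprolinol silyl ether sets the CH3-bearing carbon and, through the enamine closure, its two neighbours (all-trans). L-Selectride gives the cis-alcohol needed for the lactone, and the final Mitsunobu inverts it. Exo attack on the lactone enolate sets the side-chain centre. The acid arm comes from a chiral-pool enone by convex-face alkylation.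
- **End:** mild acid removes acetonides and silyl ethers; periodate unveils all four aldehydes beside the free primary alcohols.

Key step: step 3

Assumption: the nitro-bearing carbon of 7–9 is drawn trans to the methyl group (thermodynamic); its configuration is irrelevant because step 5 removes it. Compounds 1, 3, 5 and 18 are taken as commercial.

## Route

**Step 1**
Reactants: 1 acrolein
Product: 2 3-nitropropanal
Conditions: NaNO2, AcOH, THF/H2O, 0 °C
Reagents that add atoms: sodium nitrite, [Na+].[O-]N=O
Why: Conjugate addition of nitrite to the enal under acetic acid buffering (N-attack) should give the β-nitro aldehyde; no stereocentre is formed.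

**Step 2**
Reactants: 2 3-nitropropanal; 3 methyl (triphenylphosphoranylidene)acetate
Product: 4 methyl (E)-5-nitropent-2-enoate
Conditions: CH2Cl2, 0 °C → rt
Reagents that add atoms: none
Why: Wittig olefination with a stabilised ylide is E-selective, and its near-neutral conditions should avoid β-elimination of HNO2 from 2.

**Step 3**
Reactants: 4 methyl (E)-5-nitropent-2-enoate; 5 (E)-crotonaldehyde
Product: 7 methyl 2-[(1S,2S,3R,4R)-2-formyl-3-methyl-4-nitrocyclopentyl]acetate (all-trans), via open-chain nitro-Michael adduct 6 (not isolated)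
Conditions: (S)-α,α-diphenylprolinol TMS ether (20 mol %), PhCO2H (20 mol %), CHCl3, rt
Reagents that add atoms: none
Why: The amine condenses with 5 to an E-iminium ion; the nitronate of 4 adds to its β-carbon on the face away from the CPh2(OTMS) group, and the resulting enamine closes onto the tethered (E)-enoate by a 5-exo-trig Michael addition before hydrolysis returns the catalyst. The closest known reaction type is the amine-catalysed domino nitro-Michael/Michael annulation of ω-nitro-α,β-unsaturated esters with enals. The catalyst controls the CH3-bearing carbon (R); the formyl-bearing carbon (S) is set anti to the methyl group by attack of the enamine on its unshielded face. The CH2CO2Me-bearing carbon is set trans to the formyl group by a chair-like transition state with the enoate pseudo-equatorial. The step needs the nitronate to attack the iminium ion and not the enoate of a second molecule of 4, which the much higher electrophilicity of the iminium ion should secure. The formyl centre is epimerisable, so the all-trans array is also the thermodynamic one; the nitro-bearing centre is uncontrolled and is erased in step 5.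

**Step 4**
Reactants: 7 cascade aldehyde
Product: 9 methyl 2-[(1S,2S,3R,4R)-2-(tert-butyldimethylsilyloxymethyl)-3-methyl-4-nitrocyclopentyl]acetate, via primary alcohol 8 (not isolated)
Conditions: NaBH4, MeOH, −20 °C; then TBSCl, imidazole, DMF, 0 °C → rt
Reagents that add atoms: tert-butyldimethylsilyl chloride, CC(C)(C)[Si](C)(C)Cl
Why: Borohydride reduces only the aldehyde (nitro and ester are inert), and prompt silylation should cap the primary alcohol before it can lactonise onto the ester; this TBS group is one of the two final protecting groups.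

**Step 5**
Reactants: 9 nitro ester
Product: 11 methyl 2-[(1S,2S,3R)-2-(tert-butyldimethylsilyloxymethyl)-3-methyl-4-oxocyclopentyl]acetate, via sodium nitronate 10 (not isolated)
Conditions: NaOMe, MeOH, 0 °C; then aq. TiCl3, NH4OAc (pH 5–6), rt
Reagents that add atoms: water, O
Why: Nef reaction in its reductive TiCl3 form: the nitronate is reduced to the imine and hydrolysed to the ketone. Methoxide is degenerate with the methyl ester, the buffered medium should spare the TBS ether, and the α-methyl centre stays in its more stable trans arrangement.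

**Step 6**
Reactants: 11 cyclopentanone
Product: 13 6-(tert-butyldimethylsilyloxymethyl)-7-methyl-2-oxabicyclo[3.2.1]octan-3-one (methyl on the side of the lactone bridge, CH2OTBS on the opposite side), via cis-alkoxide ester 12 (not isolated)
Conditions: L-Selectride, THF, −78 °C → rt; aq. NH4Cl work-up
Reagents that add atoms: none
Why: The bulky hydride should attack the ketone anti to the adjacent methyl group (as with 2-alkylcyclopentanones), giving the alkoxide cis to both the methyl and the CH2CO2Me arm. This alkoxide lactonises by intramolecular transesterification; any trans-alcohol cannot lactonise and is removed as a hydroxy ester.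

**Step 7**
Reactants: 13 bridged lactone
Product: 15 4-(hydroxymethyl) derivative of 13, hydroxymethyl exo (anti to the C6–C7 bridge), via lithium enolate 14 (not isolated)
Conditions: LDA, THF, −78 °C; monomeric CH2O, −78 → −30 °C
Reagents that add atoms: formaldehyde, C=O
Why: Aldol reaction of the lactone enolate with formaldehyde; attack from the exo face (away from the two-carbon bridge, chair-like axial attack) should set the side-chain stereocentre. The lactone carbonyl arm becomes the CH2O to be acylated, and the new CH2OH is the arm that stays free.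

**Step 8**
Reactants: 15 hydroxymethyl lactone
Product: 16 bis-TBS lactone
Conditions: TBSCl, imidazole, DMF, rt
Reagents that add atoms: tert-butyldimethylsilyl chloride, CC(C)(C)[Si](C)(C)Cl
Why: Standard silylation of the only free hydroxyl; no base strong enough to epimerise the lactone α-centre is present.

**Step 9**
Reactants: 16 bis-TBS lactone
Product: 17 diol: the cyclopentane carrying cis-OH (cis to CH3), CH3, CH2OTBS and the side chain (R)-CH(CH2OH)(CH2OTBS)
Conditions: LiBH4, THF/MeOH, 0 °C → rt; aq. NH4Cl quench at 0 °C
Reagents that add atoms: none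
Why: Reduction of the lactone frees exactly the two hydroxyls that are to be acylated; silyl ethers are stable, and the cold, non-basic quench should prevent 1,3-O→O silyl migration, which would scramble the side-chain centre.

**Step 10**
Reactants: 18 (3aR,6aR)-2,2-dimethyl-3a,6a-dihydro-4H-cyclopenta[d][1,3]dioxol-4-one
Product: 19 (3aR,6aR)-2,2-dimethyltetrahydro-4H-cyclopenta[d][1,3]dioxol-4-one
Conditions: H2 (1 atm), 10% Pd/C, EtOAc, rt
Reagents that add atoms: none
Why: Catalytic hydrogenation of the enone C=C; the stereocentres are untouched.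

**Step 11**
Reactants: 19 saturated ketone
Product: 21 methyl 2-[(3aR,5S,6aR)-2,2-dimethyl-4-oxotetrahydro-4H-cyclopenta[d][1,3]dioxol-5-yl]acetate, via lithium enolate 20 (not isolated)
Conditions: LDA, THF, −78 °C; BrCH2CO2Me, DMPU, −78 → −40 °C
Reagents that add atoms: methyl bromoacetate, COC(=O)CBr
Why: Kinetic deprotonation at the CH2 side (the other α-position is a hindered oxygenated methine), then enolate alkylation from the convex face, which places the acetate arm trans to the dioxolane ring.

**Step 12**
Reactants: 21 alkylated ketone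
Product: 22 methyl 2-[(3aS,4E,5S,6aR)-4-ethylidene-2,2-dimethyltetrahydro-4H-cyclopenta[d][1,3]dioxol-5-yl]acetate
Conditions: EtPPh3Br, KHMDS, THF, −78 → 0 °C
Reagents that add atoms: ethyltriphenylphosphonium bromide, CC[P+](c1ccccc1)(c1ccccc1)c1ccccc1.[Br-]
Why: Wittig ethylidenation of the ketone in the presence of the less electrophilic ester. The ylide is expected to add anti to the acetate arm, with its methyl group turning away from the dioxolane-bearing α-carbon, which gives the E-alkene (CH3 cis to the acetate-bearing carbon). This selectivity is not assured; the minor isomer is to be removed by chromatography.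

**Step 13**
Reactants: 22 ethylidene ester
Product: 23 2-[(3aS,4E,5S,6aR)-4-ethylidene-2,2-dimethyltetrahydro-4H-cyclopenta[d][1,3]dioxol-5-yl]acetic acid
Conditions: LiOH, THF/H2O, 0 °C → rt; then 1 M HCl to pH 4
Reagents that add atoms: lithium hydroxide, [Li+].[OH-]
Why: Saponification of the methyl ester; the acetonide and the alkene are stable to base, and the stereocentre is β to the carboxyl group and cannot epimerise.

**Step 14**
Reactants: 17 diol; 23 acid
Product: 24 primary mono-ester (ring cis-OH still free)
Conditions: DIC, DMAP (cat.), CH2Cl2, −20 → 0 °C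
Reagents that add atoms: none
Why: Steglich esterification should select the primary hydroxyl over the hindered secondary one. Acylating it first removes the risk that Mitsunobu activation of the cis-1,5-diol gives a bicyclic ether by cyclodehydration.

**Step 15**
Reactants: 24 mono-ester; 23 acid
Product: 25 bis-ester (ring C–O now trans to CH3), bis-acetonide, bis-TBS ether
Conditions: PPh3, DIAD, toluene, 0 °C → rt
Reagents that add atoms: none
Why: Mitsunobu esterification: the carboxylate displaces the alkoxyphosphonium group by SN2 with inversion, which should convert the cis-alcohol into the trans-ester of the target.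

**Step 16**
Reactants: 25 protected bis-ester
Product: 26 hexaol (two cis-cyclopentane-1,2-diols and two primary alcohols)
Conditions: 1 M aq. HCl/THF (1:3), 0 °C → rt
Reagents that add atoms: none
Why: Acid hydrolysis of both acetonides and both primary TBS ethers in one operation; the esters should survive, and the low temperature is chosen to suppress 1,3-acyl migration and allylic ionisation.

**Step 17**
Reactants: 26 hexaol
Product: 27 CNP0192766.1 (target)
Conditions: NaIO4, THF/pH 7 buffer, 0 °C → rt
Reagents that add atoms: none
Why: Malaprade glycol cleavage of the two cis-1,2-diols should open both cyclopentane rings to the enal/aldehyde pairs; isolated primary alcohols and esters do not react, and the E-geometry and the stereocentres are carried over unchanged.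

## Compound list

1 | acrolein | C=CC=O | starting material
2 | 3-nitropropanal | O=CCC[N+](=O)[O-] | intermediate
3 | methyl (triphenylphosphoranylidene)acetate | COC(=O)C=P(c1ccccc1)(c1ccccc1)c1ccccc1 | starting material
4 | methyl (E)-5-nitropent-2-enoate | COC(=O)/C=C/CC[N+](=O)[O-] | intermediate
5 | (E)-crotonaldehyde | C/C=C/C=O | starting material
6 | methyl (2E,6R)-6-methyl-5-nitro-8-oxooct-2-enoate (C-5 epimers; present as its enamine) | COC(=O)/C=C/CC([N+](=O)[O-])[C@H](C)CC=O | intermediate (not isolated)
7 | methyl 2-[(1S,2S,3R,4R)-2-formyl-3-methyl-4-nitrocyclopentyl]acetate | COC(=O)C[C@@H]1C[C@@H]([N+](=O)[O-])[C@H](C)[C@H]1C=O | intermediate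
8 | methyl 2-[(1S,2S,3R,4R)-2-(hydroxymethyl)-3-methyl-4-nitrocyclopentyl]acetate | COC(=O)C[C@@H]1C[C@@H]([N+](=O)[O-])[C@H](C)[C@H]1CO | intermediate (not isolated)
9 | TBS ether of 8 | COC(=O)C[C@@H]1C[C@@H]([N+](=O)[O-])[C@H](C)[C@H]1CO[Si](C)(C)C(C)(C)C | intermediate
10 | sodium nitronate of 9 | COC(=O)C[C@@H]1CC(=[N+]([O-])[O-])[C@H](C)[C@H]1CO[Si](C)(C)C(C)(C)C.[Na+] | intermediate (not isolated)
11 | methyl 2-[(1S,2S,3R)-2-(tert-butyldimethylsilyloxymethyl)-3-methyl-4-oxocyclopentyl]acetate | COC(=O)C[C@@H]1CC(=O)[C@H](C)[C@H]1CO[Si](C)(C)C(C)(C)C | intermediate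
12 | lithium alkoxide of the cis-4-hydroxy ester (O cis to CH3 and to CH2CO2Me) | COC(=O)C[C@@H]1C[C@H]([O-])[C@H](C)[C@H]1CO[Si](C)(C)C(C)(C)C.[Li+] | intermediate (not isolated)
13 | 6-(tert-butyldimethylsilyloxymethyl)-7-methyl-2-oxabicyclo[3.2.1]octan-3-one | O=C2C[C@@H]1C[C@H](O2)[C@H](C)[C@H]1CO[Si](C)(C)C(C)(C)C | intermediate
14 | lithium enolate of 13 | [Li+].[O-]C2=C[C@@H]1C[C@H](O2)[C@H](C)[C@H]1CO[Si](C)(C)C(C)(C)C | intermediate (not isolated)
15 | 4-exo-(hydroxymethyl) lactone | O=C2[C@H](CO)[C@@H]1C[C@H](O2)[C@H](C)[C@H]1CO[Si](C)(C)C(C)(C)C | intermediate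
16 | bis-TBS lactone | O=C2[C@H](CO[Si](C)(C)C(C)(C)C)[C@@H]1C[C@H](O2)[C@H](C)[C@H]1CO[Si](C)(C)C(C)(C)C | intermediate
17 | diol: 3-(TBS-oxy)-2-[4-hydroxy-3-methyl-2-(TBS-oxymethyl)cyclopentyl]propan-1-ol, ring OH cis to CH3 | OC[C@H](CO[Si](C)(C)C(C)(C)C)[C@@H]1C[C@H](O)[C@H](C)[C@H]1CO[Si](C)(C)C(C)(C)C | intermediate
18 | (3aR,6aR)-2,2-dimethyl-3a,6a-dihydro-4H-cyclopenta[d][1,3]dioxol-4-one | CC1(C)O[C@@H]2C=CC(=O)[C@@H]2O1 | starting material
19 | (3aR,6aR)-2,2-dimethyltetrahydro-4H-cyclopenta[d][1,3]dioxol-4-one | CC1(C)O[C@@H]2CCC(=O)[C@@H]2O1 | intermediate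
20 | lithium enolate of 19 (CH2 side) | [Li+].[O-]C1=CC[C@H]2OC(C)(C)O[C@@H]12 | intermediate (not isolated)
21 | methyl 2-[(3aR,5S,6aR)-2,2-dimethyl-4-oxotetrahydro-4H-cyclopenta[d][1,3]dioxol-5-yl]acetate | COC(=O)C[C@@H]1C[C@H]2OC(C)(C)O[C@H]2C1=O | intermediate
22 | methyl 2-[(3aS,4E,5S,6aR)-4-ethylidene-2,2-dimethyltetrahydro-4H-cyclopenta[d][1,3]dioxol-5-yl]acetate | COC(=O)C[C@@H]1C[C@H]2OC(C)(C)O[C@H]2/C1=C/C | intermediate
23 | 2-[(3aS,4E,5S,6aR)-4-ethylidene-2,2-dimethyltetrahydro-4H-cyclopenta[d][1,3]dioxol-5-yl]acetic acid | O=C(O)C[C@@H]1C[C@H]2OC(C)(C)O[C@H]2/C1=C/C | intermediate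
24 | primary mono-ester of 17 with 23 | O=C(C[C@@H]1C[C@H]2OC(C)(C)O[C@H]2/C1=C/C)OC[C@H](CO[Si](C)(C)C(C)(C)C)[C@@H]1C[C@H](O)[C@H](C)[C@H]1CO[Si](C)(C)C(C)(C)C | intermediate
25 | bis-ester, bis-acetonide, bis-TBS ether | O=C(C[C@@H]1C[C@H]2OC(C)(C)O[C@H]2/C1=C/C)OC[C@H](CO[Si](C)(C)C(C)(C)C)[C@@H]1C[C@@H](OC(=O)C[C@@H]2C[C@H]3OC(C)(C)O[C@H]3/C2=C/C)[C@H](C)[C@H]1CO[Si](C)(C)C(C)(C)C | intermediate
26 | hexaol bis-ester | O=C(C[C@@H]1C[C@@H](O)[C@@H](O)/C1=C/C)OC[C@H](CO)[C@@H]1C[C@@H](OC(=O)C[C@@H]2C[C@@H](O)[C@@H](O)/C2=C/C)[C@H](C)[C@H]1CO | intermediate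
27 | CNP0192766.1 | C/C=C(/C=O)[C@@H](CC=O)CC(=O)OC[C@H](CO)[C@@H]1C[C@@H](OC(=O)C[C@H](CC=O)/C(C=O)=C\C)[C@H](C)[C@H]1CO | target

## Count and risks

Total steps: 17. Longest linear sequence: 13 (steps 1–9 and 14–17).

**Step 3 (domino annulation).** The tethered nitroalkane may add to the iminium ion slowly or unselectively, the enoate of 4 may be consumed by oligomerisation or dienamine pathways, or the sequence may stall before ring closure. Fallback: decouple the events, setting out from 5. The same catalyst adds nitromethane to 5 (a well-precedented donor) to give (R)-3-methyl-4-nitrobutanal F1. Acetalisation with HC(OMe)3 and catalytic TsOH gives dimethyl acetal F2. Pd(0)-catalysed allylation of the nitronate with methyl (E)-4-(methoxycarbonyloxy)but-2-enoate attaches the tether as acetal F3. Mild aqueous acid then releases 6, now isolated, and the route is rejoined at 6, which is cyclised to 7 in a separate amine-mediated intramolecular Michael step.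

**Step 15 (Mitsunobu inversion).** The hindered, cis-flanked alkoxyphosphonium ion may be formed slowly or may eliminate to a cyclopentene instead of being displaced. Fallback: from 24, form mesylate F4 (MsCl, Et3N, 0 °C) and displace it with the caesium salt of 23 (Cs2CO3, 18-crown-6, DMF, 50 °C) with inversion. The route is rejoined at 25.

**Step 12 (Wittig ethylidenation).** Facial and rotational control in oxaphosphetane formation may be poor, so that much of the wrong alkene geometry forms. Fallback: from 21, add lithiated ethyldiphenylphosphine oxide (n-BuLi, THF, −78 °C) to obtain the β-hydroxy phosphine oxide F5. Its diastereomers are separated, and the one that leads to the E-alkene is subjected to stereospecific syn-elimination (NaH, DMF; Horner–Wittig). The route is rejoined at 22.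

## Further compounds

F1 | step 3 | (R)-3-methyl-4-nitrobutanal | O=CC[C@@H](C)C[N+](=O)[O-]
F2 | step 3 | (R)-4,4-dimethoxy-2-methyl-1-nitrobutane | COC(OC)C[C@@H](C)C[N+](=O)[O-]
F3 | step 3 | methyl (2E,6R)-8,8-dimethoxy-6-methyl-5-nitrooct-2-enoate (C-5 epimers) | COC(=O)/C=C/CC([N+](=O)[O-])[C@H](C)CC(OC)OC
F4 | step 15 | mesylate of 24 (ring C–O cis to CH3) | O=C(C[C@@H]1C[C@H]2OC(C)(C)O[C@H]2/C1=C/C)OC[C@H](CO[Si](C)(C)C(C)(C)C)[C@@H]1C[C@H](OS(C)(=O)=O)[C@H](C)[C@H]1CO[Si](C)(C)C(C)(C)C
F5 | step 12 | methyl 2-[(3aR,5S,6aR)-4-[1-(diphenylphosphoryl)ethyl]-4-hydroxy-2,2-dimethyltetrahydro-4H-cyclopenta[d][1,3]dioxol-5-yl]acetate (separated diastereomer) | COC(=O)C[C@@H]1C[C@H]2OC(C)(C)O[C@H]2C1(O)C(C)P(=O)(c1ccccc1)c1ccccc1
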